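The route rests on disconnecting the piperidine C2–C3 bond. Piperidine C2 is bonded to C8 of flavone ring A and to N1, so before the chromone exists it is the benzylic, nitrogen-bearing CH2 of an N-Boc benzylamine. In one operation, ligand-controlled lithiation of that carbon and displacement of a terminal chloride on a four-carbon N-substituent should form C2–C3, close the piperidine and set the R stereocentre. The precursor 10 is tert-butyl N-(4-chlorobutyl)-N-(2,6-diisopropoxy-4-methoxybenzyl)carbamate. Its two isopropyl ethers later become the 7-hydroxyl and the pyranone oxygen O1 of ring C, and its methyl ether becomes 5-OMe.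

Key step: step 5

Assumption: the sense of induction is taken to mirror the (−)-sparteine series, so (+)-sparteine should give the 2R product (the CIP order N > aryl > CH2 > H is unchanged by the alkoxy groups), and ring closure at the lithiated carbon is taken to be invertive; ylide 17 is treated as a catalogue reagent.

Step 1
Reactants: 1 2,4,6-trihydroxybenzaldehyde
Product: 2 2,6-dihydroxy-4-methoxybenzaldehyde
Conditions: MeI (1.0 equiv), K2CO3 (1.0 equiv), acetone, 0 °C to rt
Reagents that add atoms: iodomethane, CI
Why: Williamson O-methylation under base-limited conditions; the 4-hydroxyl, para to the formyl group, is the most acidic and most accessible phenol, whereas the flanking hydroxyls are hindered and engaged with the carbonyl, so one equivalent of base and MeI should favour methylation at O4.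

Step 2
Reactants: 2 2,6-dihydroxy-4-methoxybenzaldehyde; 3 2-bromopropane
Product: 4 2,6-diisopropoxy-4-methoxybenzaldehyde
Conditions: 2-bromopropane (4 equiv), K2CO3 (4 equiv), DMF, 70 °C
Reagents that add atoms: 2-bromopropane (the second molar equivalent, which supplies the second isopropyl group), CC(C)Br
Why: Twofold Williamson etherification with a secondary bromide under forcing carbonate/DMF conditions should alkylate both remaining hindered phenols, each consuming one molecule of 2-bromopropane, while the excess bromide covers its loss by elimination.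

Step 3
Reactants: 4 2,6-diisopropoxy-4-methoxybenzaldehyde; 5 4-aminobutan-1-ol
Product: 8 tert-butyl N-(2,6-diisopropoxy-4-methoxybenzyl)-N-(4-hydroxybutyl)carbamate, via imine 6 (not isolated), via secondary amine 7 (not isolated)
Conditions: MeOH, 3 Å MS, rt; NaBH4, 0 °C; then Boc2O, rt
Reagents that add atoms: di-tert-butyl dicarbonate, CC(C)(C)OC(=O)OC(=O)OC(C)(C)C
Why: Stepwise reductive amination (imine condensation, then borohydride reduction) followed in the same flask by N-selective carbamoylation of the secondary amine over the primary alcohol; pre-forming the imine avoids direct reduction of the hindered aldehyde, and an amino alcohol cannot self-cyclise as a 4-haloamine would.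

Step 4
Reactants: 8 tert-butyl N-(2,6-diisopropoxy-4-methoxybenzyl)-N-(4-hydroxybutyl)carbamate
Product: 10 tert-butyl N-(4-chlorobutyl)-N-(2,6-diisopropoxy-4-methoxybenzyl)carbamate, via mesylate 9 (not isolated)
Conditions: MsCl, Et3N, CH2Cl2, 0 °C; then LiCl, DMF, 50 °C
Reagents that add atoms: lithium chloride, [Li+].[Cl-]
Why: Sulfonylation of the primary alcohol and SN2 displacement by chloride (Finkelstein-type) run under basic to neutral conditions that spare the acid-labile carbamate and the electron-rich benzylamine, and the non-nucleophilic carbamate nitrogen keeps the chlorobutyl chain from closing to a pyrrolidinium.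

Step 5
Reactants: 10 tert-butyl N-(4-chlorobutyl)-N-(2,6-diisopropoxy-4-methoxybenzyl)carbamate
Product: 12 tert-butyl (R)-2-(2,6-diisopropoxy-4-methoxyphenyl)piperidine-1-carboxylate, via benzylic organolithium 11 (not isolated)
Conditions: s-BuLi (1.3 equiv), (+)-sparteine (1.3 equiv), PhMe, −78 °C; MeOH
Reagents that add atoms: none
Why: The Boc carbonyl pre-complexes s-BuLi·(+)-sparteine and delivers the base to one enantiotopic benzylic hydrogen (complex-induced proximity), giving the dipole-stabilised, ligand-bound α-amino benzyllithium 11, which is expected to hold its configuration in toluene at −78 °C long enough to be captured by the tethered primary chloride. The closest known reaction type is the sparteine-mediated lithiation–cyclisation of N-Boc-N-(ω-chloroalkyl)benzylamines to 2-arylpyrrolidines and 2-arylpiperidines, of which this aryl group with two ortho alkoxy substituents is an untested member. The piperidine closes by a 6-exo-tet displacement that forms C2–C3. The single stereocentre (C2, R) is set by reagent control: the chiral diamine selects the proton and the carbanion must alkylate faster than it epimerises. The step needs benzylic rather than ring lithiation (arene C3 and C5 each lie between two oxygens) and substitution rather than lithium–halogen exchange or elimination; the carbamate-directed deprotonation, the bulky and weakly coordinating isopropoxy groups with no acidic protons, the non-coordinating solvent and chloride as nucleofuge are what should secure this.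

Step 6
Reactants: 12 tert-butyl (R)-2-(2,6-diisopropoxy-4-methoxyphenyl)piperidine-1-carboxylate
Product: 14 tert-butyl (R)-2-(2,6-dihydroxy-4-methoxyphenyl)piperidine-1-carboxylate, via aminodiphenol 13 (not isolated)
Conditions: BCl3 (6 equiv), CH2Cl2, −78 to 0 °C; MeOH, evaporate; then Boc2O (1.05 equiv), NaHCO3, THF–H2O, rt
Reagents that add atoms: di-tert-butyl dicarbonate, CC(C)(C)OC(=O)OC(=O)OC(C)(C)C
Why: Lewis-acid dealkylation, in which BCl3 cleaves the secondary alkyl aryl ethers far faster than the methyl ether and also strips the tert-butyl carbamate, followed at once by N-selective carbamoylation of the oxidation-prone aminodiphenol under aqueous bicarbonate; C2 is not a reacting centre and should keep its configuration at low temperature.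

Step 7
Reactants: 14 tert-butyl (R)-2-(2,6-dihydroxy-4-methoxyphenyl)piperidine-1-carboxylate
Product: 16 tert-butyl (R)-2-(3-formyl-2,6-dihydroxy-4-methoxyphenyl)piperidine-1-carboxylate, via hydroxymethylphenol 15 (not isolated)
Conditions: MgCl2 (3 equiv), Et3N (6 equiv), (CH2O)n (3 equiv), THF, 65 °C
Reagents that add atoms: paraformaldehyde (as formaldehyde), C=O
Why: Magnesium-mediated ortho-formylation of a phenol (Casnati–Skattebøl), in which the magnesium phenoxide directs formaldehyde to the adjacent ring carbon and a second formaldehyde oxidises the benzylic alkoxide by hydride transfer; arene C3 and C5 are equivalent by rotation about the aryl–C2 bond, so a limited formaldehyde charge should give one mono-aldehyde.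

Step 8
Reactants: 16 tert-butyl (R)-2-(3-formyl-2,6-dihydroxy-4-methoxyphenyl)piperidine-1-carboxylate; 17 dimethylsulfoxonium benzoylmethylide
Product: 19 tert-butyl (R)-2-(7-hydroxy-5-methoxy-4-oxo-2-phenyl-4H-chromen-8-yl)piperidine-1-carboxylate, via 1,3-diketone 18 (not isolated)
Conditions: [Cp*RhCl2]2 (4 mol %), AgSbF6 (16 mol %), PivOH (0.5 equiv), ClCH2CH2Cl, 80 °C
Reagents that add atoms: none
Why: Phenol-directed activation of the formyl C–H bond by the Cp*Rh catalyst (trivalent rhodium), carbene formation from the sulfoxonium ylide with loss of DMSO and migratory insertion give the 1,3-diketone, which cyclodehydrates through the phenol next to the new ketone to the 2-phenylchromen-4-one (C–H acylmethylation/annulation of salicylaldehydes); only the hydroxyl ortho to the aldehyde can direct and cyclise, which fixes 5-OMe, 7-OH and the 8-piperidinyl group.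

Step 9
Reactants: 19 tert-butyl (R)-2-(7-hydroxy-5-methoxy-4-oxo-2-phenyl-4H-chromen-8-yl)piperidine-1-carboxylate
Product: 20 7-hydroxy-5-methoxy-2-phenyl-8-[(2R)-piperidin-2-yl]-4H-chromen-4-one
Conditions: CF3CO2H, CH2Cl2, 0 °C; aq. NaHCO3
Reagents that add atoms: none
Why: Acidolysis of the tert-butyl carbamate (protonation, then loss of isobutene and CO2) at 0 °C; once nitrogen is protonated the benzylic C–N bond is a poor leaving group, so C2 should stay R, and the chromone and methyl ether are inert to CF3CO2H.

Compound list

1 | 2,4,6-trihydroxybenzaldehyde | O=Cc1c(O)cc(O)cc1O | starting material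
2 | 2,6-dihydroxy-4-methoxybenzaldehyde | COc1cc(O)c(C=O)c(O)c1 | intermediate
3 | 2-bromopropane | CC(C)Br | starting material
4 | 2,6-diisopropoxy-4-methoxybenzaldehyde | COc1cc(OC(C)C)c(C=O)c(OC(C)C)c1 | intermediate
5 | 4-aminobutan-1-ol | NCCCCO | starting material
6 | (E)-4-[(2,6-diisopropoxy-4-methoxybenzylidene)amino]butan-1-ol | COc1cc(OC(C)C)c(/C=N/CCCCO)c(OC(C)C)c1 | intermediate
7 | 4-[(2,6-diisopropoxy-4-methoxybenzyl)amino]butan-1-ol | COc1cc(OC(C)C)c(CNCCCCO)c(OC(C)C)c1 | intermediate
8 | tert-butyl N-(2,6-diisopropoxy-4-methoxybenzyl)-N-(4-hydroxybutyl)carbamate | COc1cc(OC(C)C)c(CN(CCCCO)C(=O)OC(C)(C)C)c(OC(C)C)c1 | intermediate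
9 | 4-[(tert-butoxycarbonyl)(2,6-diisopropoxy-4-methoxybenzyl)amino]butyl methanesulfonate | COc1cc(OC(C)C)c(CN(CCCCOS(C)(=O)=O)C(=O)OC(C)(C)C)c(OC(C)C)c1 | intermediate
10 | tert-butyl N-(4-chlorobutyl)-N-(2,6-diisopropoxy-4-methoxybenzyl)carbamate | COc1cc(OC(C)C)c(CN(CCCCCl)C(=O)OC(C)(C)C)c(OC(C)C)c1 | intermediate
11 | (S)-benzylic lithio derivative of 10, lithium on the carbon between the aryl ring and nitrogen (sparteine ligand omitted) | COc1cc(OC(C)C)c([C@@H](N(CCCCCl)C(=O)OC(C)(C)C)[Li])c(OC(C)C)c1 | intermediate
12 | tert-butyl (R)-2-(2,6-diisopropoxy-4-methoxyphenyl)piperidine-1-carboxylate | COc1cc(OC(C)C)c([C@H]2CCCCN2C(=O)OC(C)(C)C)c(OC(C)C)c1 | intermediate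
13 | (R)-2-(2,6-dihydroxy-4-methoxyphenyl)piperidine (present as its hydrochloride) | COc1cc(O)c([C@H]2CCCCN2)c(O)c1 | intermediate
14 | tert-butyl (R)-2-(2,6-dihydroxy-4-methoxyphenyl)piperidine-1-carboxylate | COc1cc(O)c([C@H]2CCCCN2C(=O)OC(C)(C)C)c(O)c1 | intermediate
15 | tert-butyl (R)-2-[2,6-dihydroxy-3-(hydroxymethyl)-4-methoxyphenyl]piperidine-1-carboxylate | COc1cc(O)c([C@H]2CCCCN2C(=O)OC(C)(C)C)c(O)c1CO | intermediate
16 | tert-butyl (R)-2-(3-formyl-2,6-dihydroxy-4-methoxyphenyl)piperidine-1-carboxylate | COc1cc(O)c([C@H]2CCCCN2C(=O)OC(C)(C)C)c(O)c1C=O | intermediate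
17 | dimethylsulfoxonium benzoylmethylide | CS(C)(=O)=CC(=O)c1ccccc1 | starting material
18 | tert-butyl (R)-2-[2,6-dihydroxy-4-methoxy-3-(3-oxo-3-phenylpropanoyl)phenyl]piperidine-1-carboxylate | COc1cc(O)c([C@H]2CCCCN2C(=O)OC(C)(C)C)c(O)c1C(=O)CC(=O)c1ccccc1 | intermediate
19 | tert-butyl (R)-2-(7-hydroxy-5-methoxy-4-oxo-2-phenyl-4H-chromen-8-yl)piperidine-1-carboxylate | COc1cc(O)c([C@H]2CCCCN2C(=O)OC(C)(C)C)c2oc(-c3ccccc3)cc(=O)c12 | intermediate
20 | 7-hydroxy-5-methoxy-2-phenyl-8-[(2R)-piperidin-2-yl]-4H-chromen-4-one (CNP0140822.1) | COc1cc(O)c([C@H]2CCCCN2)c2oc(-c3ccccc3)cc(=O)c12 | target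

Total step count: 9. Longest linear sequence: 9 steps (1 to 20).

Steps most likely to fail

1. Step 5. Deprotonation may be sluggish, because the two ortho ethers twist the benzylic C–H bonds out of conjugation with an electron-rich ring. Ring lithiation between OiPr and OMe may compete. The organolithium may also partly epimerise before the slower six-membered closure, lowering the enantiomeric purity. The fallback replaces asymmetric deprotonation by auxiliary-controlled addition to an imine; it sets out from 4 and comes back at 12. Condensation of 4 with (S)-2-methylpropane-2-sulfinamide (Ti(OEt)4, THF, 60 °C) should give (S,E)-N-(2,6-diisopropoxy-4-methoxybenzylidene)-2-methylpropane-2-sulfinamide F1. 4-Chlorobutylmagnesium bromide F2, prepared from 1-bromo-4-chlorobutane and Mg in THF, is added in CH2Cl2 at −48 °C. The six-membered magnesium chelate should direct the alkyl group to the face that gives (S)-N-[(R)-5-chloro-1-(2,6-diisopropoxy-4-methoxyphenyl)pentyl]-2-methylpropane-2-sulfinamide F3. The diastereomers are separable, and the antipodal auxiliary is available should ortho-alkoxy chelation reverse the sense. NaH in DMF then closes the ring by N-alkylation to (R)-1-[(S)-tert-butylsulfinyl]-2-(2,6-diisopropoxy-4-methoxyphenyl)piperidine F4. HCl in MeOH removes the sulfinyl group to give (R)-2-(2,6-diisopropoxy-4-methoxyphenyl)piperidine F5, and Boc2O returns the route to 12.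

2. Step 6. The Lewis acid, bound to the carbamate, may ionise the benzylic C–N bond next to the trioxygenated ring; reversible ring opening would erode the configuration. Liberated tert-butyl cations may alkylate the nucleophilic ring, and prolonged exposure may also cleave the methyl ether. The fallback separates the two deprotections, so that the Lewis acid never meets an N-acyl benzylic amine; it sets out from 12 and comes back at 13. HCl in dioxane at 0 °C should remove only the carbamate and give (R)-2-(2,6-diisopropoxy-4-methoxyphenyl)piperidinium chloride F6. BCl3 in CH2Cl2 then acts on an ammonium salt that offers no carbonyl donor and a poor nucleofuge at the benzylic carbon. The ether cleavage rejoins the route at 13, which is carbamoylated to 14 as in step 6.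

3. Step 8. The carbamate or the second phenol may bind and inhibit the cationic rhodium catalyst, cyclodehydration of the diketone may stall, and the carbamate may be lost under acid at 80 °C. The fallback builds the pyranone by palladium-catalysed carbonylation and also bypasses step 7; it sets out from 14 and comes back at 19. NIS (1.0 equiv) in MeCN at −20 °C should iodinate the one type of free ring position to give tert-butyl (R)-2-(2,6-dihydroxy-3-iodo-4-methoxyphenyl)piperidine-1-carboxylate F7. PdCl2(PPh3)2, CO (1 atm), phenylacetylene and Et2NH at 60 °C should then effect carbonylative Sonogashira coupling to tert-butyl (R)-2-[2,6-dihydroxy-4-methoxy-3-(3-phenylprop-2-ynoyl)phenyl]piperidine-1-carboxylate F8. Under the amine, the adjacent phenol closes onto the alkyne in the 6-endo mode to give 19.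

Further compounds

F1 | step 5 | (S,E)-N-(2,6-diisopropoxy-4-methoxybenzylidene)-2-methylpropane-2-sulfinamide | COc1cc(OC(C)C)c(/C=N/[S@@](=O)C(C)(C)C)c(OC(C)C)c1
F2 | step 5 | 4-chlorobutylmagnesium bromide | ClCCCC[Mg]Br
F3 | step 5 | (S)-N-[(R)-5-chloro-1-(2,6-diisopropoxy-4-methoxyphenyl)pentyl]-2-methylpropane-2-sulfinamide | CC(C)(C)[S@](=O)N[C@H](CCCCCl)c1c(OC(C)C)cc(OC)cc1OC(C)C
F4 | step 5 | (R)-1-[(S)-tert-butylsulfinyl]-2-(2,6-diisopropoxy-4-methoxyphenyl)piperidine | COc1cc(OC(C)C)c([C@H]2CCCCN2[S@@](=O)C(C)(C)C)c(OC(C)C)c1
F5 | step 5 | (R)-2-(2,6-diisopropoxy-4-methoxyphenyl)piperidine | COc1cc(OC(C)C)c([C@H]2CCCCN2)c(OC(C)C)c1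
F6 | step 6 | (R)-2-(2,6-diisopropoxy-4-methoxyphenyl)piperidinium chloride | COc1cc(OC(C)C)c([C@H]2CCCC[NH2+]2)c(OC(C)C)c1.[Cl-]
F7 | step 8 | tert-butyl (R)-2-(2,6-dihydroxy-3-iodo-4-methoxyphenyl)piperidine-1-carboxylate | COc1cc(O)c([C@H]2CCCCN2C(=O)OC(C)(C)C)c(O)c1I
F8 | step 8 | tert-butyl (R)-2-[2,6-dihydroxy-4-methoxy-3-(3-phenylprop-2-ynoyl)phenyl]piperidine-1-carboxylate | COc1cc(O)c([C@H]2CCCCN2C(=O)OC(C)(C)C)c(O)c1C(=O)C#Cc1ccccc1
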